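**Assumption (one line):** in step 1 the antipode of the phosphoramidite ligand that gives the 3S adduct is used; bicyclic compounds carry naphthalene locants (C-1 bears the carboxyl carbon, C-5 the side chain) and α means the face of H-8a.

## Retrosynthetic overview

1. 27 ⇐ 26 (O-acetylation) ⇐ 24 (SN2 ester demethylation) ⇐ alkyne 21 (Me3Al/Cp2ZrCl2 carboalumination then CH2O gives the E-alkene) ⇐ aldehyde 20.
2. C-5 quaternary centre and 4,4a-alkene ⇐ bicyclic enone 14: CuBr·SMe2-catalysed 1,4-addition of Grignard 15 anti to the C-6 methyl, then enol triflate and Pd(PPh3)4/Bu3SnH reduction.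
3. Key C–C bond, ring A ⇐ acetylcyclohexene 8 + methyl methacrylate 9: intermolecular Michael addition of the lithium dienolate, then ring-closing Michael addition (sets C-1 and C-8a); bromination/dehydrobromination gives 14.
4. 8 ⇐ (2R,3S)-2,3-dimethylcyclohexanone 4 (kinetic enol triflate, Stille acylation) ⇐ asymmetric 1,4-methylation of 2-methylcyclohexenone 1.
5. Ring order: ring B (from 1) first, ring A second (step 4).

## Forward route

Step 1
Reactants: 1 2-methylcyclohex-2-en-1-one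
Product: 4 (2R,3S)-2,3-dimethylcyclohexan-1-one, via aluminium enolate 2 (not isolated), via cis ketone epimer 3 (not isolated)
Conditions: Me3Al (1.4 equiv), Cu(O2CC4H3S) (2 mol %), chiral binaphthol phosphoramidite ligand (4 mol %), Et2O, −30 °C; aq. NH4Cl; then NaOMe (0.1 equiv), MeOH, 25 °C; chromatography to remove residual cis epimer
Reagents that add atoms: trimethylaluminium, C[Al](C)C
Why: Asymmetric conjugate addition of methyl to the enone, in which the phosphoramidite-ligated Cu(O2CC4H3S) catalyst sets C-3 as S, followed by methoxide equilibration of the epimerisable C-2 to the diequatorial trans (2R) isomer.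

Step 2
Reactants: 4 (2R,3S)-2,3-dimethylcyclohexan-1-one
Product: 6 (5S,6R)-5,6-dimethylcyclohex-1-en-1-yl trifluoromethanesulfonate, via lithium enolate 5 (not isolated)
Conditions: LiN(iPr)2 (1.05 equiv), THF, −78 °C; PhNTf2 (1.1 equiv), −78 → 0 °C
Reagents that add atoms: N-phenylbis(trifluoromethanesulfonimide), O=S(=O)(N(c1ccccc1)S(=O)(=O)C(F)(F)F)C(F)(F)F
Why: Kinetic deprotonation at the unsubstituted C-6 methylene and O-sulfonylation of that enolate (enol triflate formation) give the less substituted vinyl triflate while the C-2 and C-3 stereocenters stay untouched.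

Step 3
Reactants: 6 (5S,6R)-5,6-dimethylcyclohex-1-en-1-yl trifluoromethanesulfonate
Product: 8 1-[(5S,6R)-5,6-dimethylcyclohex-1-en-1-yl]ethan-1-one, via ethoxy diene 7 (not isolated)
Conditions: tributyl(1-ethoxyvinyl)stannane (1.2 equiv), Pd(PPh3)4 (5 mol %), LiCl (3 equiv), THF, 65 °C; then 1 M HCl, 25 °C
Reagents that add atoms: tributyl(1-ethoxyvinyl)stannane, CCCC[Sn](CCCC)(CCCC)C(=C)OCC; water, O
Why: Stille cross-coupling of the vinyl triflate with an acetyl-anion equivalent and hydrolysis of the enol ether deliver the conjugated methyl ketone without affecting either stereocenter.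

Step 4
Reactants: 8 1-[(5S,6R)-5,6-dimethylcyclohex-1-en-1-yl]ethan-1-one; 9 methyl methacrylate
Product: 13 methyl (1S,4aR,5R,6S,8aS)-4a-bromo-1,5,6-trimethyl-4-oxodecahydronaphthalene-1-carboxylate, via lithium dienolate 10 (not isolated), via ester enolate 11 (not isolated), via bicyclic enolate 12 (not isolated)
Conditions: LiN(iPr)2 (1.05 equiv), THF, −78 °C; 9 (1.1 equiv), −78 → 0 °C; then Br2 (1.0 equiv), −78 °C
Reagents that add atoms: bromine, BrBr
Why: Key step, an intermolecular Michael addition of dienolate 10 to 9 followed by ring-closing Michael addition of ester enolate 11 (double Michael annulation) and enolate bromination, in which the pseudoaxial methyl next to the acyl-bearing alkene carbon of 8 (allylic 1,2-strain) shields the α face so that C-1 bonds to C-8a on the β face, the lithium-bridged endo arrangement puts CO2Me cis to the C-8a–C-8 bond (setting C-1 and C-8a), and bromine enters enolate 12 from the α face because the β face is screened by the axial C-1 ester and the C-6 methyl.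

Step 5
Reactants: 13 methyl (1S,4aR,5R,6S,8aS)-4a-bromo-1,5,6-trimethyl-4-oxodecahydronaphthalene-1-carboxylate
Product: 14 methyl (1S,6S,8aR)-1,5,6-trimethyl-4-oxo-1,2,3,4,6,7,8,8a-octahydronaphthalene-1-carboxylate
Conditions: Li2CO3 (3 equiv), LiBr (3 equiv), DMF, 120 °C
Reagents that add atoms: none
Why: E2 dehydrobromination in which only H-5 can become anti-periplanar to the α C-4a–Br bond (H-8a is cis to bromine), so the tetrasubstituted 4a,5-enone forms regioselectively, the temporary C-5 and C-4a stereocenters vanish and C-8a is preserved.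

Step 6
Reactants: 14 methyl (1S,6S,8aR)-1,5,6-trimethyl-4-oxo-1,2,3,4,6,7,8,8a-octahydronaphthalene-1-carboxylate; 15 [2-(1,3-dioxolan-2-yl)ethyl]magnesium bromide
Product: 16 methyl (1S,5R,6S,8aR)-5-[2-(1,3-dioxolan-2-yl)ethyl]-1,5,6-trimethyl-4-[(trimethylsilyl)oxy]-1,2,3,5,6,7,8,8a-octahydronaphthalene-1-carboxylate
Conditions: 15 (3 equiv), CuBr·SMe2 (20 mol %), Me3SiCl (3 equiv), HMPA (3 equiv), THF, −78 → −40 °C; Et3N, then aq. NaHCO3
Reagents that add atoms: chlorotrimethylsilane, C[Si](C)(C)Cl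
Why: CuBr·SMe2-catalysed, Me3SiCl-accelerated conjugate addition of the Grignard reagent to the s-cis enone, in which the nucleophile attacks C-5 axially and anti to the adjacent pseudoaxial C-6 methyl so that the new chain is cis to H-8a (C-5 becomes R), while silylation traps the enolate regiospecifically at C-4/C-4a.

Step 7
Reactants: 16 methyl (1S,5R,6S,8aR)-5-[2-(1,3-dioxolan-2-yl)ethyl]-1,5,6-trimethyl-4-[(trimethylsilyl)oxy]-1,2,3,5,6,7,8,8a-octahydronaphthalene-1-carboxylate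
Product: 18 methyl (1S,5R,6S,8aR)-5-[2-(1,3-dioxolan-2-yl)ethyl]-1,5,6-trimethyl-4-{[(trifluoromethyl)sulfonyl]oxy}-1,2,3,5,6,7,8,8a-octahydronaphthalene-1-carboxylate, via cesium enolate 17 (not isolated)
Conditions: CsF (2 equiv), PhNTf2 (1.3 equiv), DME, 25 °C
Reagents that add atoms: N-phenylbis(trifluoromethanesulfonimide), O=S(=O)(N(c1ccccc1)S(=O)(=O)C(F)(F)F)C(F)(F)F
Why: Fluoride-induced desilylation releases the regiodefined enolate, which is O-triflated in situ (enol triflate formation), fixing the double bond between C-4 and C-4a.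

Step 8
Reactants: 18 methyl (1S,5R,6S,8aR)-5-[2-(1,3-dioxolan-2-yl)ethyl]-1,5,6-trimethyl-4-{[(trifluoromethyl)sulfonyl]oxy}-1,2,3,5,6,7,8,8a-octahydronaphthalene-1-carboxylate
Product: 19 methyl (1S,5R,6S,8aR)-5-[2-(1,3-dioxolan-2-yl)ethyl]-1,5,6-trimethyl-1,2,3,5,6,7,8,8a-octahydronaphthalene-1-carboxylate
Conditions: Bu3SnH (1.5 equiv), Pd(PPh3)4 (5 mol %), LiCl (3 equiv), THF, 60 °C
Reagents that add atoms: none
Why: Pd(PPh3)4-catalysed reduction of the enol triflate with tin hydride replaces OTf by H without moving the double bond, giving the trisubstituted 4,4a-alkene.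

Step 9
Reactants: 19 methyl (1S,5R,6S,8aR)-5-[2-(1,3-dioxolan-2-yl)ethyl]-1,5,6-trimethyl-1,2,3,5,6,7,8,8a-octahydronaphthalene-1-carboxylate
Product: 20 methyl (1S,5R,6S,8aR)-1,5,6-trimethyl-5-(3-oxopropyl)-1,2,3,5,6,7,8,8a-octahydronaphthalene-1-carboxylate
Conditions: 1 M HCl, THF, 25 °C
Reagents that add atoms: water, O
Why: Acid-catalysed acetal hydrolysis unmasks the aldehyde under conditions too mild to move the trisubstituted alkene or touch the hindered ester.

Step 10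
Reactants: 20 methyl (1S,5R,6S,8aR)-1,5,6-trimethyl-5-(3-oxopropyl)-1,2,3,5,6,7,8,8a-octahydronaphthalene-1-carboxylate
Product: 21 methyl (1S,5R,6S,8aR)-5-(but-3-yn-1-yl)-1,5,6-trimethyl-1,2,3,5,6,7,8,8a-octahydronaphthalene-1-carboxylate
Conditions: dimethyl (1-diazo-2-oxopropyl)phosphonate (1.3 equiv), K2CO3 (2 equiv), MeOH, 0 → 25 °C
Reagents that add atoms: dimethyl (1-diazo-2-oxopropyl)phosphonate, CC(=O)C(=[N+]=[N-])P(=O)(OC)OC
Why: Ohira–Bestmann (Seyferth–Gilbert) homologation converts the aldehyde into the terminal alkyne under weakly basic conditions that leave the methyl ester in methanol unchanged.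

Step 11
Reactants: 21 methyl (1S,5R,6S,8aR)-5-(but-3-yn-1-yl)-1,5,6-trimethyl-1,2,3,5,6,7,8,8a-octahydronaphthalene-1-carboxylate
Product: 24 methyl (1S,5R,6S,8aR)-5-[(3E)-5-hydroxy-3-methylpent-3-en-1-yl]-1,5,6-trimethyl-1,2,3,5,6,7,8,8a-octahydronaphthalene-1-carboxylate, via alkenylalane 22 (not isolated), via lithium alanate 23 (not isolated)
Conditions: Me3Al (3 equiv), Cp2ZrCl2 (0.3 equiv), CH2Cl2, 0 → 25 °C; volatiles removed; n-BuLi (1.1 equiv), THF, −78 °C; (CH2O)n, −78 → 25 °C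
Reagents that add atoms: trimethylaluminium, C[Al](C)C; formaldehyde (from paraformaldehyde), C=O
Why: Negishi Cp2ZrCl2-catalysed syn carboalumination places methyl on the internal alkyne carbon and aluminium on the terminus, and hydroxymethylation of the derived alanate with formaldehyde occurs with retention, giving the E trisubstituted allylic alcohol.

Step 12
Reactants: 24 methyl (1S,5R,6S,8aR)-5-[(3E)-5-hydroxy-3-methylpent-3-en-1-yl]-1,5,6-trimethyl-1,2,3,5,6,7,8,8a-octahydronaphthalene-1-carboxylate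
Product: 26 (1S,5R,6S,8aR)-5-[(3E)-5-hydroxy-3-methylpent-3-en-1-yl]-1,5,6-trimethyl-1,2,3,5,6,7,8,8a-octahydronaphthalene-1-carboxylic acid, via sodium carboxylate 25 (not isolated)
Conditions: NaSEt (5 equiv), DMF, 100 °C; then 1 M HCl
Reagents that add atoms: none
Why: SN2 O-demethylation of the hindered tertiary methyl ester by ethanethiolate cleaves the O–CH3 bond instead of attacking the shielded carbonyl, leaving the alkenes and C-1 untouched.

Step 13
Reactants: 26 (1S,5R,6S,8aR)-5-[(3E)-5-hydroxy-3-methylpent-3-en-1-yl]-1,5,6-trimethyl-1,2,3,5,6,7,8,8a-octahydronaphthalene-1-carboxylic acid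
Product: 27 (1S,5R,6S,8aR)-5-[(3E)-5-(acetyloxy)-3-methylpent-3-en-1-yl]-1,5,6-trimethyl-1,2,3,5,6,7,8,8a-octahydronaphthalene-1-carboxylic acid
Conditions: Ac2O (1.5 equiv), pyridine, DMAP (5 mol %), CH2Cl2, 0 → 25 °C; aq. NaHCO3 work-up
Reagents that add atoms: acetic anhydride, CC(=O)OC(C)=O
Why: Nucleophile-catalysed O-acetylation of the primary allylic alcohol, with any mixed anhydride of the hindered acid being hydrolysed during the bicarbonate work-up.

## Compound list

1 | 2-methylcyclohex-2-en-1-one | CC1=CCCCC1=O | starting material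
2 | dimethylaluminium (3S)-2,3-dimethylcyclohex-1-en-1-olate | C[Al](C)OC1=C(C)[C@@H](C)CCC1 | intermediate
3 | (2S,3S)-2,3-dimethylcyclohexan-1-one (cis epimer) | O=C1CCC[C@H](C)[C@@H]1C | intermediate
4 | (2R,3S)-2,3-dimethylcyclohexan-1-one | O=C1CCC[C@H](C)[C@H]1C | intermediate
5 | lithium (5S,6R)-5,6-dimethylcyclohex-1-en-1-olate | [Li]OC1=CCC[C@H](C)[C@H]1C | intermediate
6 | (5S,6R)-5,6-dimethylcyclohex-1-en-1-yl trifluoromethanesulfonate | O=S(=O)(OC1=CCC[C@H](C)[C@H]1C)C(F)(F)F | intermediate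
7 | (5S,6R)-1-(1-ethoxyethenyl)-5,6-dimethylcyclohex-1-ene | CCOC(=C)C1=CCC[C@H](C)[C@H]1C | intermediate
8 | 1-[(5S,6R)-5,6-dimethylcyclohex-1-en-1-yl]ethan-1-one | CC(=O)C1=CCC[C@H](C)[C@H]1C | intermediate
9 | methyl methacrylate | C=C(C)C(=O)OC | starting material
10 | lithium 1-[(5S,6R)-5,6-dimethylcyclohex-1-en-1-yl]ethen-1-olate | C=C(O[Li])C1=CCC[C@H](C)[C@H]1C | intermediate
11 | lithium enolate of methyl 5-[(5S,6R)-5,6-dimethylcyclohex-1-en-1-yl]-2-methyl-5-oxopentanoate | COC(O[Li])=C(C)CCC(=O)C1=CCC[C@H](C)[C@H]1C | intermediate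
12 | methyl (1S,5R,6S,8aR)-4-(lithiooxy)-1,5,6-trimethyl-1,2,3,5,6,7,8,8a-octahydronaphthalene-1-carboxylate | C[C@H]1C2=C(O[Li])CC[C@](C)(C(=O)OC)[C@@H]2CC[C@@H]1C | intermediate
13 | methyl (1S,4aR,5R,6S,8aS)-4a-bromo-1,5,6-trimethyl-4-oxodecahydronaphthalene-1-carboxylate | C[C@H]1[C@]2(Br)C(=O)CC[C@](C)(C(=O)OC)[C@@H]2CC[C@@H]1C | intermediate
14 | methyl (1S,6S,8aR)-1,5,6-trimethyl-4-oxo-1,2,3,4,6,7,8,8a-octahydronaphthalene-1-carboxylate | CC1=C2C(=O)CC[C@](C)(C(=O)OC)[C@@H]2CC[C@@H]1C | intermediate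
15 | [2-(1,3-dioxolan-2-yl)ethyl]magnesium bromide | Br[Mg]CCC1OCCO1 | starting material
16 | methyl (1S,5R,6S,8aR)-5-[2-(1,3-dioxolan-2-yl)ethyl]-1,5,6-trimethyl-4-[(trimethylsilyl)oxy]-1,2,3,5,6,7,8,8a-octahydronaphthalene-1-carboxylate | C1(CC[C@@]2(C)C3=C(O[Si](C)(C)C)CC[C@](C)(C(=O)OC)[C@@H]3CC[C@@H]2C)OCCO1 | intermediate
17 | cesium enolate, methyl (1S,5R,6S,8aR)-4-(cesiooxy)-5-[2-(1,3-dioxolan-2-yl)ethyl]-1,5,6-trimethyl-1,2,3,5,6,7,8,8a-octahydronaphthalene-1-carboxylate | C1(CC[C@@]2(C)C3=C(O[Cs])CC[C@](C)(C(=O)OC)[C@@H]3CC[C@@H]2C)OCCO1 | intermediate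
18 | methyl (1S,5R,6S,8aR)-5-[2-(1,3-dioxolan-2-yl)ethyl]-1,5,6-trimethyl-4-{[(trifluoromethyl)sulfonyl]oxy}-1,2,3,5,6,7,8,8a-octahydronaphthalene-1-carboxylate | C1(CC[C@@]2(C)C3=C(OS(=O)(=O)C(F)(F)F)CC[C@](C)(C(=O)OC)[C@@H]3CC[C@@H]2C)OCCO1 | intermediate
19 | methyl (1S,5R,6S,8aR)-5-[2-(1,3-dioxolan-2-yl)ethyl]-1,5,6-trimethyl-1,2,3,5,6,7,8,8a-octahydronaphthalene-1-carboxylate | C1(CC[C@@]2(C)C3=CCC[C@](C)(C(=O)OC)[C@@H]3CC[C@@H]2C)OCCO1 | intermediate
20 | methyl (1S,5R,6S,8aR)-1,5,6-trimethyl-5-(3-oxopropyl)-1,2,3,5,6,7,8,8a-octahydronaphthalene-1-carboxylate | O=CCC[C@@]1(C)C2=CCC[C@](C)(C(=O)OC)[C@@H]2CC[C@@H]1C | intermediate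
21 | methyl (1S,5R,6S,8aR)-5-(but-3-yn-1-yl)-1,5,6-trimethyl-1,2,3,5,6,7,8,8a-octahydronaphthalene-1-carboxylate | C#CCC[C@@]1(C)C2=CCC[C@](C)(C(=O)OC)[C@@H]2CC[C@@H]1C | intermediate
22 | (E)-alkenyl(dimethyl)alane from 21 | C[Al](C)/C=C(\C)CC[C@@]1(C)C2=CCC[C@](C)(C(=O)OC)[C@@H]2CC[C@@H]1C | intermediate
23 | lithium (E)-alkenyl(butyl)dimethylaluminate from 22 | [Li+].CCCC[Al-](C)(C)/C=C(\C)CC[C@@]1(C)C2=CCC[C@](C)(C(=O)OC)[C@@H]2CC[C@@H]1C | intermediate
24 | methyl (1S,5R,6S,8aR)-5-[(3E)-5-hydroxy-3-methylpent-3-en-1-yl]-1,5,6-trimethyl-1,2,3,5,6,7,8,8a-octahydronaphthalene-1-carboxylate | OC/C=C(\C)CC[C@@]1(C)C2=CCC[C@](C)(C(=O)OC)[C@@H]2CC[C@@H]1C | intermediate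
25 | sodium (1S,5R,6S,8aR)-5-[(3E)-5-hydroxy-3-methylpent-3-en-1-yl]-1,5,6-trimethyl-1,2,3,5,6,7,8,8a-octahydronaphthalene-1-carboxylate | [Na+].OC/C=C(\C)CC[C@@]1(C)C2=CCC[C@](C)(C(=O)[O-])[C@@H]2CC[C@@H]1C | intermediate
26 | (1S,5R,6S,8aR)-5-[(3E)-5-hydroxy-3-methylpent-3-en-1-yl]-1,5,6-trimethyl-1,2,3,5,6,7,8,8a-octahydronaphthalene-1-carboxylic acid | OC/C=C(\C)CC[C@@]1(C)C2=CCC[C@](C)(C(=O)O)[C@@H]2CC[C@@H]1C | intermediate
27 | (1S,5R,6S,8aR)-5-[(3E)-5-(acetyloxy)-3-methylpent-3-en-1-yl]-1,5,6-trimethyl-1,2,3,5,6,7,8,8a-octahydronaphthalene-1-carboxylic acid | CC(=O)OC/C=C(\C)CC[C@@]1(C)C2=CCC[C@](C)(C(=O)O)[C@@H]2CC[C@@H]1C | target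

## Step count and risks

Total step count: 13. Longest linear sequence: 13 steps (1 → 27; 9 and 15 are commercial and enter directly).

The three steps most likely to fail:

**Step 4 (double Michael annulation).** Ester enolate 11 may be quenched by proton transfer before ring closure, 9 may oligomerise, or face and endo control may be weaker than argued. Fallback: setting out from 8, O-silylation (t-BuMe2SiOTf, Et3N, CH2Cl2) gives the 2-silyloxy diene F1. A thermal or Me2AlCl-promoted Diels–Alder reaction of F1 with 9 gives the bicyclic silyl enol ether F2 with the same regiochemistry. Br2 at −78 °C converts F2 into 13, where the route is rejoined.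

**Step 5 (dehydrobromination).** The regiochemistry depends on the bromide configuration; if bromine were delivered to the β face, anti elimination would run toward C-8a and destroy that stereocenter. Fallback: setting out from 8, enolate 12 is generated as in step 4 but quenched with PhSeBr to give the α-selanyl ketone F3. H2O2 oxidises it to the selenoxide F4, whose syn elimination needs the cis H-5 and so gives 14, where the route is rejoined.

**Step 6 (1,4-addition to the tetrasubstituted enone).** The addition may be slow or give 1,2-addition. Fallback: setting out from 14, LiBH(s-Bu)3 reduces the ketone from the equatorial side to the α allylic alcohol F5. Johnson–Claisen rearrangement (CH3C(OEt)3, cat. EtCO2H, 140 °C) transfers chirality suprafacially from C-4 to C-5 and gives the 4,4a-alkene diester F6. LiBH4 reduces only the unhindered ethyl ester to the primary alcohol F7, and I2/PPh3/imidazole gives the iodide F8. LiC≡CH·H2NCH2CH2NH2 in DMSO then gives alkyne 21, where the route is rejoined.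

## Further compounds

F1 | step 4 | tert-butyl({1-[(5S,6R)-5,6-dimethylcyclohex-1-en-1-yl]ethenyl}oxy)dimethylsilane | C=C(O[Si](C)(C)C(C)(C)C)C1=CCC[C@H](C)[C@H]1C
F2 | step 4 | methyl (1S,5R,6S,8aR)-4-{[tert-butyl(dimethyl)silyl]oxy}-1,5,6-trimethyl-1,2,3,5,6,7,8,8a-octahydronaphthalene-1-carboxylate | C[C@H]1C2=C(O[Si](C)(C)C(C)(C)C)CC[C@](C)(C(=O)OC)[C@@H]2CC[C@@H]1C
F3 | step 5 | methyl (1S,4aS,5R,6S,8aS)-1,5,6-trimethyl-4-oxo-4a-(phenylselanyl)decahydronaphthalene-1-carboxylate | C[C@H]1[C@@]2([Se]c3ccccc3)C(=O)CC[C@](C)(C(=O)OC)[C@@H]2CC[C@@H]1C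
F4 | step 5 | methyl (1S,4aS,5R,6S,8aS)-1,5,6-trimethyl-4-oxo-4a-(phenylseleninyl)decahydronaphthalene-1-carboxylate | C[C@H]1[C@@]2([Se](=O)c3ccccc3)C(=O)CC[C@](C)(C(=O)OC)[C@@H]2CC[C@@H]1C
F5 | step 6 | methyl (1S,4S,6S,8aR)-4-hydroxy-1,5,6-trimethyl-1,2,3,4,6,7,8,8a-octahydronaphthalene-1-carboxylate | CC1=C2[C@@H](O)CC[C@](C)(C(=O)OC)[C@@H]2CC[C@@H]1C
F6 | step 6 | methyl (1S,5R,6S,8aR)-5-(2-ethoxy-2-oxoethyl)-1,5,6-trimethyl-1,2,3,5,6,7,8,8a-octahydronaphthalene-1-carboxylate | CCOC(=O)C[C@@]1(C)C2=CCC[C@](C)(C(=O)OC)[C@@H]2CC[C@@H]1C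
F7 | step 6 | methyl (1S,5R,6S,8aR)-5-(2-hydroxyethyl)-1,5,6-trimethyl-1,2,3,5,6,7,8,8a-octahydronaphthalene-1-carboxylate | OCC[C@@]1(C)C2=CCC[C@](C)(C(=O)OC)[C@@H]2CC[C@@H]1C
F8 | step 6 | methyl (1S,5R,6S,8aR)-5-(2-iodoethyl)-1,5,6-trimethyl-1,2,3,5,6,7,8,8a-octahydronaphthalene-1-carboxylate | ICC[C@@]1(C)C2=CCC[C@](C)(C(=O)OC)[C@@H]2CC[C@@H]1C
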